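**Retrosynthetic overview**
1. Salimabromide ⇒ saturated, bromine-free keto lactone: the enone comes from a last-step ketone dehydrogenation, the two aryl bromides from a late electrophilic bromination.
2. Keto lactone ⇒ one C9–C10 bond: the β-carbon of a dihydronaphthalene enal, made nucleophilic as an NHC homoenolate, adds to a tethered α-keto aldehyde carbon and the alkoxide lactonises. Both carbons are normally electrophilic. This closes the seven-membered ring and the lactone and sets C9, C10 and C13 from C14.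
3. Enal/keto aldehyde ⇒ β-keto ester whose quaternary C14 comes from a copper-catalysed asymmetric conjugate methylation of a cyclic alkylidene β-keto ester (the only enantio-determining step).
4. Alkylidene β-keto ester ⇒ vinyl triflate + four-carbon acetonide tether (B-alkyl Suzuki) ⇒ Friedel–Crafts closure of an acyl-malonate enol triflate ⇒ 2-(4-ethylphenyl)-2-methylpropanoic acid + diethyl malonate.
5. Ring order: arene (purchased) → carbocyclic ring of the tetralin (step 3) → cycloheptanone and γ-lactone together (step 9).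

Labels and one assumption: target carbons are called C9 (ArCH), C10 (OCH), C12 (lactone C=O), C13, C14 (C–CH3), C15=C16 (alkene), C17 (ketone), C18 (CMe2), in which salimabromide is (9S,10S,13R,14R); (4S)-4-ethenyl-2,2-dimethyl-1,3-dioxolane is assumed to be purchasable (the racemate would serve equally, because that centre ends as the C17 carbonyl).

**Step 1**
Reactants: 1 2-(4-ethylphenyl)-2-methylpropanoic acid; 2 diethyl malonate
Product: 4 diethyl 2-[2-(4-ethylphenyl)-2-methylpropanoyl]propanedioate, via acid chloride 3 (not isolated)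
Conditions: (COCl)2, cat. DMF, CH2Cl2, 0 °C → rt; then 2, MgCl2, Et3N, MeCN, 0 °C → rt
Reagents that add atoms: none
Why: The magnesium-chelated malonate is C-acylated by the hindered acid chloride under soft enolisation (magnesium-mediated malonate C-acylation), giving the fully enolised acyl malonate.

**Step 2**
Reactants: 4 diethyl 2-[2-(4-ethylphenyl)-2-methylpropanoyl]propanedioate
Product: 5 diethyl 2-{2-(4-ethylphenyl)-2-methyl-1-[(trifluoromethanesulfonyl)oxy]propylidene}propanedioate
Conditions: Tf2O, Et3N, CH2Cl2, −78 → 0 °C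
Reagents that add atoms: trifluoromethanesulfonic anhydride, O=S(=O)(OS(=O)(=O)C(F)(F)F)C(F)(F)F
Why: The acyl malonate enolises only towards the malonate carbon, so O-sulfonylation (enol triflate formation) gives one geometry-free vinyl triflate and fixes, before ring closure, that the leaving group sits on the future C14.

**Step 3**
Reactants: 5 diethyl 2-{2-(4-ethylphenyl)-2-methyl-1-[(trifluoromethanesulfonyl)oxy]propylidene}propanedioate
Product: 6 ethyl 7-ethyl-4,4-dimethyl-1-oxo-3-[(trifluoromethanesulfonyl)oxy]-1,4-dihydronaphthalene-2-carboxylate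
Conditions: P2O5/MeSO3H (Eaton's reagent), 60 °C
Reagents that add atoms: none
Why: Intramolecular Friedel–Crafts acylation by the ester that lies cis to the aryl-bearing CMe2 group closes the six-membered ring at either of the two equivalent ortho positions, and the vinyl triflate survives the anhydrous acid.

**Step 4**
Reactants: 6 ethyl 7-ethyl-4,4-dimethyl-1-oxo-3-[(trifluoromethanesulfonyl)oxy]-1,4-dihydronaphthalene-2-carboxylate; 7 (4S)-4-ethenyl-2,2-dimethyl-1,3-dioxolane
Product: 9 ethyl 3-{2-[(4S)-2,2-dimethyl-1,3-dioxolan-4-yl]ethyl}-7-ethyl-4,4-dimethyl-1-oxo-1,4-dihydronaphthalene-2-carboxylate, via alkylborane 8 (not isolated)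
Conditions: 7, 9-BBN, THF, 0 °C → rt; then 6, Pd(dppf)Cl2 (5 mol%), K3PO4 (3 M aq.), DMF, 50 °C
Reagents that add atoms: none
Why: Anti-Markovnikov hydroboration of 7 followed by B-alkyl Suzuki–Miyaura coupling at the electron-poor vinyl triflate puts the four-carbon tether (C15–C16–C17–C10) on C14 without touching the dioxolane stereocentre.

**Step 5**
Reactants: 9 ethyl 3-{2-[(4S)-2,2-dimethyl-1,3-dioxolan-4-yl]ethyl}-7-ethyl-4,4-dimethyl-1-oxo-1,4-dihydronaphthalene-2-carboxylate
Product: 10 ethyl (3S)-3-{2-[(4S)-2,2-dimethyl-1,3-dioxolan-4-yl]ethyl}-7-ethyl-1-hydroxy-3,4,4-trimethyl-3,4-dihydronaphthalene-2-carboxylate (enol form of the β-keto ester)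
Conditions: AlMe3 (2 equiv), Cu(OTf)2 (5 mol%), (S)-N,N-bis[(S)-1-phenylethyl]dinaphtho[2,1-d:1′,2′-f][1,3,2]dioxaphosphepin-4-amine (10 mol%), Et2O, −30 °C; then aq. NH4Cl
Reagents that add atoms: trimethylaluminium, C[Al](C)C
Why: Copper-catalysed asymmetric conjugate addition of AlMe3 to the doubly activated alkylidene β-keto ester delivers the small methyl nucleophile to one face of C14 under control of the chiral phosphoramidite complex of monovalent copper formed in situ, creating the quaternary (3S) centre next to CMe2 (the ligand antipode is the one found to give this sense).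

**Step 6**
Reactants: 10 ethyl (3S)-3-{2-[(4S)-2,2-dimethyl-1,3-dioxolan-4-yl]ethyl}-7-ethyl-1-hydroxy-3,4,4-trimethyl-3,4-dihydronaphthalene-2-carboxylate
Product: 11 (3R)-3-{2-[(4S)-2,2-dimethyl-1,3-dioxolan-4-yl]ethyl}-7-ethyl-2-(hydroxymethyl)-3,4,4-trimethyl-1,2,3,4-tetrahydronaphthalen-1-ol (epimers at C1 and C2)
Conditions: LiAlH4, THF, 0 °C → rt
Reagents that add atoms: none
Why: Hydride reduction of both carbonyls of the β-keto ester gives the 1,3-diol, whose two new centres form as a mixture that is erased in step 7 while C14 is untouched (its descriptor changes to R only through the priority rules).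

**Step 7**
Reactants: 11 (3R)-3-{2-[(4S)-2,2-dimethyl-1,3-dioxolan-4-yl]ethyl}-7-ethyl-2-(hydroxymethyl)-3,4,4-trimethyl-1,2,3,4-tetrahydronaphthalen-1-ol
Product: 12 (2S)-4-[(2S)-6-ethyl-3-(hydroxymethyl)-1,1,2-trimethyl-1,2-dihydronaphthalen-2-yl]butane-1,2-diol
Conditions: p-TsOH·H2O (0.2 equiv), toluene, 80 °C; then THF/H2O, 50 °C
Reagents that add atoms: none
Why: Acid-catalysed E1 dehydration of the benzylic alcohol gives the aryl-conjugated C9=C13 alkene and the same acid hydrolyses the acetonide (acetal hydrolysis), leaving C14 and the diol centre unchanged.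

**Step 8**
Reactants: 12 (2S)-4-[(2S)-6-ethyl-3-(hydroxymethyl)-1,1,2-trimethyl-1,2-dihydronaphthalen-2-yl]butane-1,2-diol
Product: 13 4-[(2S)-6-ethyl-3-formyl-1,1,2-trimethyl-1,2-dihydronaphthalen-2-yl]-2-oxobutanal
Conditions: IBX (4 equiv), DMSO, rt; used crude
Reagents that add atoms: none
Why: IBX oxidation converts the allylic alcohol into the enal and the terminal 1,2-diol into the α-keto aldehyde without C–C cleavage, and the quaternary C14 cannot epimerise.

**Step 9**
Reactants: 13 4-[(2S)-6-ethyl-3-formyl-1,1,2-trimethyl-1,2-dihydronaphthalen-2-yl]-2-oxobutanal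
Product: 14 keto lactone: bromine-free C15–C16-saturated salimabromide (C9 S; C10 S; C13 R; C14 R)
Conditions: 2-mesityl-6,7-dihydro-5H-pyrrolo[2,1-c][1,2,4]triazol-2-ium chloride (20 mol%), i-Pr2NEt (20 mol%), 4 Å MS, THF, 40 °C
Reagents that add atoms: none
Why: Proposed new method: the carbene adds to the enal aldehyde to give the Breslow intermediate, which turns the enal β-carbon C9 into a homoenolate nucleophile that attacks the highly electrophilic tethered glyoxal carbon C10 on the only face the tether can reach (syn to the tether on C14), after which tautomerisation to the acyl azolium and acylation by the new C10 alkoxide close the γ-lactone and release the catalyst, so the seven-membered ring and the lactone form together and C9, C10 and C13 are fixed by the bridged-ring geometry relative to C14 (C10 and C13 can epimerise, being α to the ketone and to the acyl azolium, until lactonisation traps the one isomer that can close); the closest known reaction type is the NHC-catalysed homoenolate annulation of enals with aldehydes to γ-butyrolactones, here intramolecular with an α-branched cyclic enal, while carbene addition to the glyoxal is expected to be reversible and the weak base limits enolisation of the keto aldehyde.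

**Step 10**
Reactants: 14 keto lactone: bromine-free C15–C16-saturated salimabromide
Product: 15 dibromo keto lactone: C15–C16-saturated salimabromide (C9 S; C10 S; C13 R; C14 R)
Conditions: Br2 (2.2 equiv), AgOTf (2.2 equiv), CH2Cl2/CF3CO2H, −20 → 0 °C
Reagents that add atoms: bromine, BrBr
Why: Silver-assisted electrophilic aromatic bromination attacks the two ring positions ortho to the ethyl group, each also ortho or para to a second alkyl substituent, whereas the third C–H is flanked by CMe2 and activated by one alkyl group only, and the low temperature keeps the ketone from enolising.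

**Step 11**
Reactants: 15 dibromo keto lactone: C15–C16-saturated salimabromide
Product: 16 salimabromide
Conditions: IBX (2.5 equiv), DMSO/PhF, 75 °C
Reagents that add atoms: none
Why: IBX-mediated α,β-dehydrogenation of the ketone can only proceed towards C16, because C10 is a lactone-bearing bridgehead and C14 is quaternary, so the C15=C16 enone forms regioselectively, the electron-poor dibromoarene resists benzylic oxidation, and no stereocentre is touched.

**Compound list**
1 | 2-(4-ethylphenyl)-2-methylpropanoic acid | CCc1ccc(cc1)C(C)(C)C(=O)O | starting material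
2 | diethyl malonate | CCOC(=O)CC(=O)OCC | starting material
3 | 2-(4-ethylphenyl)-2-methylpropanoyl chloride | CCc1ccc(cc1)C(C)(C)C(Cl)=O | intermediate
4 | diethyl 2-[2-(4-ethylphenyl)-2-methylpropanoyl]propanedioate | CCc1ccc(cc1)C(C)(C)C(=O)C(C(=O)OCC)C(=O)OCC | intermediate
5 | diethyl 2-{2-(4-ethylphenyl)-2-methyl-1-[(trifluoromethanesulfonyl)oxy]propylidene}propanedioate | CCc1ccc(cc1)C(C)(C)C(OS(=O)(=O)C(F)(F)F)=C(C(=O)OCC)C(=O)OCC | intermediate
6 | ethyl 7-ethyl-4,4-dimethyl-1-oxo-3-[(trifluoromethanesulfonyl)oxy]-1,4-dihydronaphthalene-2-carboxylate | CCOC(=O)C1=C(OS(=O)(=O)C(F)(F)F)C(C)(C)c2ccc(CC)cc2C1=O | intermediate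
7 | (4S)-4-ethenyl-2,2-dimethyl-1,3-dioxolane | C=C[C@H]1COC(C)(C)O1 | starting material
8 | 9-{2-[(4S)-2,2-dimethyl-1,3-dioxolan-4-yl]ethyl}-9-borabicyclo[3.3.1]nonane | CC1(C)OC[C@H](CCB2C3CCCC2CCC3)O1 | intermediate
9 | ethyl 3-{2-[(4S)-2,2-dimethyl-1,3-dioxolan-4-yl]ethyl}-7-ethyl-4,4-dimethyl-1-oxo-1,4-dihydronaphthalene-2-carboxylate | CCOC(=O)C1=C(CC[C@H]3COC(C)(C)O3)C(C)(C)c2ccc(CC)cc2C1=O | intermediate
10 | ethyl (3S)-3-{2-[(4S)-2,2-dimethyl-1,3-dioxolan-4-yl]ethyl}-7-ethyl-1-hydroxy-3,4,4-trimethyl-3,4-dihydronaphthalene-2-carboxylate (enol form of the β-keto ester) | CCc1ccc2c(c1)C(O)=C(C(=O)OCC)[C@@](C)(CC[C@H]3COC(C)(C)O3)C2(C)C | intermediate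
11 | (3R)-3-{2-[(4S)-2,2-dimethyl-1,3-dioxolan-4-yl]ethyl}-7-ethyl-2-(hydroxymethyl)-3,4,4-trimethyl-1,2,3,4-tetrahydronaphthalen-1-ol, mixture of epimers at C1 and C2 (both removed in step 7) | CCc1ccc2c(c1)C(O)C(CO)[C@@](C)(CC[C@H]3COC(C)(C)O3)C2(C)C | intermediate
12 | (2S)-4-[(2S)-6-ethyl-3-(hydroxymethyl)-1,1,2-trimethyl-1,2-dihydronaphthalen-2-yl]butane-1,2-diol | CCc1ccc2c(c1)C=C(CO)[C@@](C)(CC[C@H](O)CO)C2(C)C | intermediate
13 | 4-[(2S)-6-ethyl-3-formyl-1,1,2-trimethyl-1,2-dihydronaphthalen-2-yl]-2-oxobutanal | CCc1ccc2c(c1)C=C(C=O)[C@@](C)(CCC(=O)C=O)C2(C)C | intermediate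
14 | keto lactone: salimabromide without the two bromines and with C15–C16 saturated, (9S,10S,13R,14R) | CCc1ccc2c(c1)[C@H]1[C@@H]3OC(=O)[C@H]1[C@@](C)(CCC3=O)C2(C)C | intermediate
15 | dibromo keto lactone: salimabromide with C15–C16 saturated, (9S,10S,13R,14R) | CCc1c(Br)cc2c(c1Br)[C@H]1[C@@H]3OC(=O)[C@H]1[C@@](C)(CCC3=O)C2(C)C | intermediate
16 | salimabromide, (9S,10S,13R,14R) | CCc1c(Br)cc2c(c1Br)[C@H]1[C@@H]3OC(=O)[C@H]1[C@@](C)(C=CC3=O)C2(C)C | target

**Totals**
Total step count: 11. Longest linear sequence: 11 steps (1 → 16); 2 and 7 are purchased and enter directly.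

**Three steps most likely to fail, each with one fallback**

First, step 5. Methyl must add to a β-carbon flanked by CMe2, and both rate and enantioselectivity are uncertain. The fallback makes the quaternary centre by 1,3-chirality transfer and sets out from 9.
- Corey–Bakshi–Shibata reduction of the aryl ketone with BH3·SMe2 and (S)-1-methyl-3,3-diphenyltetrahydro-1H,3H-pyrrolo[1,2-c][1,3,2]oxazaborole (catalyst antipode chosen for the 1R alcohol) gives ethyl (1R)-3-{2-[(4S)-2,2-dimethyl-1,3-dioxolan-4-yl]ethyl}-7-ethyl-1-hydroxy-4,4-dimethyl-1,4-dihydronaphthalene-2-carboxylate F1.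
- Esterification with picolinic acid (DCC, DMAP) gives ethyl (1R)-3-{2-[(4S)-2,2-dimethyl-1,3-dioxolan-4-yl]ethyl}-7-ethyl-4,4-dimethyl-1-[(pyridine-2-carbonyl)oxy]-1,4-dihydronaphthalene-2-carboxylate F2.
- MeMgBr with CuBr·SMe2 in THF at −40 °C delivers methyl to C14 anti to the leaving group (anti-SN2′ allylic substitution) and moves the alkene to C9=C13, giving ethyl (3S)-3-{2-[(4S)-2,2-dimethyl-1,3-dioxolan-4-yl]ethyl}-7-ethyl-3,4,4-trimethyl-3,4-dihydronaphthalene-2-carboxylate F3.
- i-Bu2AlH reduces the ester to [(3S)-3-{2-[(4S)-2,2-dimethyl-1,3-dioxolan-4-yl]ethyl}-7-ethyl-3,4,4-trimethyl-3,4-dihydronaphthalen-2-yl]methanol F4.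
- Aqueous acid removes the acetonide and the route is rejoined at 12.

Second, step 9. The α-branched enal may be too hindered for the carbene, or the keto aldehyde may react by aldol or Stetter pathways. The fallback replaces the homoenolate step by a normal-polarity enolate Michael addition and sets out from 12.
- MnO2 oxidises only the allylic alcohol, giving (2S)-2-[(3S)-3,4-dihydroxybutyl]-6-ethyl-1,1,2-trimethyl-1,2-dihydronaphthalene-3-carbaldehyde F5.
- Bu2SnO followed by NBS oxidises the secondary hydroxyl of the stannylene acetal, giving (2S)-6-ethyl-2-(4-hydroxy-3-oxobutyl)-1,1,2-trimethyl-1,2-dihydronaphthalene-3-carbaldehyde F6.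
- DBU then promotes intramolecular Michael addition of the α-hydroxy ketone enolate carbon C10 to the enal β-carbon C9, and the hydroxyl closes onto the aldehyde to give the lactol of 14 (C12 hemiacetal, anomer mixture) F7.
- Oxidation of the lactol (TEMPO, PhI(OAc)2) gives 14, where the route is rejoined.

Third, step 10. The second bromine must enter a hindered position and the ketone may be α-brominated. The fallback uses that side reaction, sets out from 14 and makes step 11 unnecessary.
- Excess bromine (3.3 equiv Br2, 2.2 equiv AgOTf, then warming in the acid formed) brominates both ring positions and the ketone α-carbon C16, giving 16-bromo-15,16-dihydrosalimabromide (C16 epimers) F8.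
- Li2CO3 and LiBr in DMF at 120 °C eliminate HBr to form the C15=C16 enone, so the route is rejoined directly at 16.

**Further compounds**
F1 | step 5 | ethyl (1R)-3-{2-[(4S)-2,2-dimethyl-1,3-dioxolan-4-yl]ethyl}-7-ethyl-1-hydroxy-4,4-dimethyl-1,4-dihydronaphthalene-2-carboxylate | CCc1ccc2c(c1)[C@@H](O)C(C(=O)OCC)=C(CC[C@H]3COC(C)(C)O3)C2(C)C
F2 | step 5 | ethyl (1R)-3-{2-[(4S)-2,2-dimethyl-1,3-dioxolan-4-yl]ethyl}-7-ethyl-4,4-dimethyl-1-[(pyridine-2-carbonyl)oxy]-1,4-dihydronaphthalene-2-carboxylate | CCc1ccc2c(c1)[C@@H](OC(=O)c3ccccn3)C(C(=O)OCC)=C(CC[C@H]4COC(C)(C)O4)C2(C)C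
F3 | step 5 | ethyl (3S)-3-{2-[(4S)-2,2-dimethyl-1,3-dioxolan-4-yl]ethyl}-7-ethyl-3,4,4-trimethyl-3,4-dihydronaphthalene-2-carboxylate | CCc1ccc2c(c1)C=C(C(=O)OCC)[C@@](C)(CC[C@H]3COC(C)(C)O3)C2(C)C
F4 | step 5 | [(3S)-3-{2-[(4S)-2,2-dimethyl-1,3-dioxolan-4-yl]ethyl}-7-ethyl-3,4,4-trimethyl-3,4-dihydronaphthalen-2-yl]methanol | CCc1ccc2c(c1)C=C(CO)[C@@](C)(CC[C@H]3COC(C)(C)O3)C2(C)C
F5 | step 9 | (2S)-2-[(3S)-3,4-dihydroxybutyl]-6-ethyl-1,1,2-trimethyl-1,2-dihydronaphthalene-3-carbaldehyde | CCc1ccc2c(c1)C=C(C=O)[C@@](C)(CC[C@H](O)CO)C2(C)C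
F6 | step 9 | (2S)-6-ethyl-2-(4-hydroxy-3-oxobutyl)-1,1,2-trimethyl-1,2-dihydronaphthalene-3-carbaldehyde | CCc1ccc2c(c1)C=C(C=O)[C@@](C)(CCC(=O)CO)C2(C)C
F7 | step 9 | lactol of 14 (C12 hemiacetal, anomer mixture) | CCc1ccc2c(c1)[C@H]1[C@@H]3OC(O)[C@H]1[C@@](C)(CCC3=O)C2(C)C
F8 | step 10 | 16-bromo-15,16-dihydrosalimabromide (C16 epimers) | CCc1c(Br)cc2c(c1Br)[C@H]1[C@@H]3OC(=O)[C@H]1[C@@](C)(CC(Br)C3=O)C2(C)C
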